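## Structural features

Grevirobstol B is an achiral 22-membered cyclophane in which two benzene rings are joined twice: by an unbranched chain of sixteen methylene groups from ring A C3 to ring B C6, and by one ether oxygen from ring A C5 to ring B C1 (ring atoms: 16 CH2, ring A C3–C5, O, ring B C1 and C6). Ring A is a 1,3,5-trisubstituted phenol with its hydroxyl at C1. Ring B carries the ether oxygen at C1 between a hydroxyl at C2 and the chain at C6, with a second hydroxyl at C4, so it is a very electron-rich 1,2,4-trioxygenated ring. There is no stereogenic centre, and the long tether should not allow configurationally stable planar chirality, so nothing has to be controlled in three dimensions. The fragile part is ring B once its phenols are free (air oxidation in base); the chain is inert. The real difficulty is the diaryl ether: its oxygen sits on a ring B carbon flanked by the C2 oxygen and the C6 alkyl group, and the bond must exist inside a large ring, where copper- or palladium-mediated phenol arylations are least dependable. The key step uses the fact that the ring A C5–O–ring B C1 unit is an aryl benzoate minus its carbonyl group: with a CO written between ring A C5 and the oxygen, the hindered ether becomes a 23-membered lactone that can be closed by acyl transfer and then contracted.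

## Logic of the disconnections

**19 back to 18.** The three O–CH3 bonds are added. Methyl ethers are the one phenol protection that survives organolithium, Grignard and borane reagents as well as hot zerovalent nickel, and a single group for all three positions means one final operation. The demand on the forward step is cleavage of three aryl methyl ethers without touching the diaryl ether, which has no sp3 carbon on oxygen.

**18 back to 17.** The ring A C5–O bond is cut and a carbonyl group is placed between the two atoms. The hindered macrocyclic ether is exchanged for an aryl ester, a linkage that closes large rings readily; the gain is that ring closure and the difficult C–O bond formation are separated. The forward step must insert nickel at the acyl C–O bond only, expel CO and then eliminate reductively at C–O. Three choices in 17 serve this: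
- All oxygens are methyl ethers, because aryl esters, carbamates and sulfonates would themselves be opened by zerovalent nickel, benzyl ethers offer a benzylic C–O bond, and silyl ethers would not last in hot phosphate.
- The ring A methoxy group is meta to C5, where it acts as a weak inductive acceptor.
- The ring B C2 methoxy group lies next to the ester oxygen and can act as a hemilabile donor.

**17 back to 15.** The ester C(=O)–O bond to ring B C1 is cut. Macrolactonisation is the most dependable way to close a ring of this size, and the open-chain hydroxy acid is far simpler. The forward step must acylate a phenol that has two ortho substituents, at high dilution.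

**15 back to 11 and 12.** The ring A C3–CH2 bond is cut (sp2–sp3), and the acid is traced to its methyl ester. This is the most convergent cut, and 12 is a catalogue compound that already has bromine, methoxy and ester in the 1,3,5 pattern, so ring A needs neither a statistical mono-methylation of a dihydroxybenzoate nor a sulfonylation. The forward step needs hydroboration of the terminal alkene in the presence of a free phenol, cross-coupling at the ring A C–Br bond, and ester hydrolysis in the same flask.

**11 back to 8 and 7.** The ring B C1–O bond is traced to a C–Br bond and then to a C–H bond. In 7 the position ortho to the chain and para to a methoxy group is the inherent site of electrophilic substitution, and its two copies are equivalent, so ring B can start from a symmetric ring. The forward steps need monobromination at that carbon (not between the methoxy groups, not at the alkene) and a bromine-to-oxygen exchange that leaves the alkene alone.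

**7 back to 4 and 5.** The chain is cut between its fifth and sixth carbon counted from ring B (sp3–sp3). This divides the sixteen carbons into a C5 and a C11 piece, both from catalogue alkenyl halides, and the alkene needed later is already present in 5. The forward step needs a Grignard reagent from a primary chloride and a copper-catalysed alkyl–alkyl coupling that leaves the alkene alone.

**4 back to 1 and 2.** The ring B C6–CH2 bond is cut (sp2–sp3). A symmetric aryl bromide and a chloroalkene replace a longer olefination, hydrogenation, reduction and activation sequence. The forward step needs palladium to react at C–Br and leave the primary C–Cl bond for the next step.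

## Other disconnections considered

**Alternative 1:** The cut removes two bonds of ring B, C1–C6 and C2–C3, so ring B does not exist before the key step and the macrocycle is closed through C1–C6. In the forward sense the open-chain precursor A2 (a ring A aryloxymalonate whose C16 tether ends in a methyl ynone) would be treated with Cs2CO3 and then NaOMe at high dilution. The malonate carbon adds to the ynone β-carbon, the methyl ketone enolate attacks one ester, and the macrocyclic dienone A1 results. A1 must still lose its ester group to aromatise and then one methyl ether.
- In its favour: the ether oxygen is attached to C1 while that carbon is still sp3, by O-alkylation of a ring A phenol, so no hindered aryl–oxygen coupling is needed. Both ring B hydroxyls arrive unprotected from carbonyl groups.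
- Better than the chosen plan: every elementary step belongs to a known reaction type, and two rings and two C–C bonds form in one operation against one bond.
- Against it here: the ring-closing event is the attack of a fully substituted, aryloxy-bearing carbanion on a β-alkyl ynone. That addition is hindered and reversible and competes with intermolecular addition, so the key step itself needs high dilution, whereas the chosen contraction is unimolecular. The ynone can isomerise by propargylic deprotonation or take up methoxide, the adduct must place the acetyl group cis to the malonate carbon before the second ring can close, and the β-keto ester of A1 is open to retro-Claisen cleavage until it is decarboxylated.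
- Step economy: about equal. A2 needs the same kind of chain assembly plus ynone and malonate installation, and the end game has two operations in place of one.
- Overall: stronger on precedent and on protecting-group economy at ring B; the chosen plan is stronger in leaving ring closure to a dependable acyl transfer.

**Alternative 2:** The cut is at the two phenolic C–O bonds, ring A C1–O and ring B C4–O, which are traced to C–H bonds of the macrocycle A4 that carries only the ring B C2 methoxy group. In the forward sense [Ir(OMe)(cod)]2 with 4,4'-di-tert-butyl-2,2'-bipyridine and bis(pinacolato)diboron would give the bis(boronate) A3; oxidation of both C–B bonds and one demethylation would finish.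
- In its favour: ring A C1 is the only ring A C–H without an ortho substituent, and ring B C4 is the only such C–H of ring B, so steric control should point to exactly these two carbons.
- Better than the chosen plan: the reaction type is established on meta-disubstituted and 1,2,3-trisubstituted arenes, so it is the safer on mechanism. The building blocks are also simpler, since ring A needs no oxygen beyond the ether and ring B can come from a guaiacol-type unit whose phenol oxygen is already flanked correctly, with no bromination and hydroxylation.
- Against it here: it does not make the macrocyclic diaryl ether. A4 contains the same doubly ortho-substituted ether in the same ring, so the central problem is only moved and needs a key step of its own. Both rings must be borylated to completion, and minor attack next to the small methoxy group at ring B C3 or next to the ether oxygen at ring A C6 would give isomers late in the route.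
- Step economy: equal at best once a ring closure for A4 is added, with two extra late operations.
- Overall: it solves the easier part of the structure (where two hydroxyls go). It is compatible with the chosen contraction and not a rival to it.

**Alternative 3:** The cut takes ring A apart at C1–C6 and C4–C5 (and, through the electrocyclisation, C1–C2). In the forward sense the precursor A6 (the aryl ethynyl ether of the ring B phenol, its C16 tether ending in a 3-alkylcyclobutenone) would be heated at high dilution. Ring opening to a vinylketene, [2+2] addition to the ynol ether, a second ring opening, six-electron closure and tautomerisation would give A5 with the ring A phenol free.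
- In its favour: the oxygen on the hindered ring B carbon is introduced as an alkynyl ether of a phenol, not by arylation. The benzannulation places hydroxyl, chain and ether oxygen 1,3,5 by its own regiochemistry, and it needs no reagent or metal.
- Better than the chosen plan: the ring A hydroxyl arrives unprotected, so one methyl ether fewer has to be removed, and two rings and three bonds form at once.
- Equal to the chosen plan: a 22-membered version of this benzannulation has no direct precedent, so both key steps are extrapolations.
- Against it here: the macrocyclising [2+2] step joins a transient vinylketene, present only at low stationary concentration, to a remote and only moderately nucleophilic aryl ynol ether. It is entropically costly and competes with ketene dimerisation. A6 also carries two sensitive groups at the two ends of the chain, which should cost more steps than the way to 17.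
- Step economy: the chosen plan should be shorter, and its entropic cost is paid in a reliable acyl transfer.

Key step: step 7

Remark on the chemistry: 5-chloropent-1-ene, 1-bromo-3,5-dimethoxybenzene, 11-bromo-1-undecene and methyl 3-bromo-5-methoxybenzoate are treated as catalogue chemicals. Ring positions are numbered ring A C1 (OH), C3 (chain), C5 (ether O) and ring B C1 (ether O), C2 and C4 (OH), C6 (chain). The ring count 16 + 3 + 1 + 2 = 22 holds for 18 and 19, and 23 for 17.

## Route

Step 1
Reactants: 1 5-chloropent-1-ene; 2 1-bromo-3,5-dimethoxybenzene
Product: 4 1-(5-chloropentyl)-3,5-dimethoxybenzene, via B-(5-chloropentyl)-9-BBN 3 (not isolated)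
Conditions: 9-BBN (1.1 equiv), THF, 0 °C to rt; then 2, Pd(dppf)Cl2 (3 mol %), aq. K3PO4, THF/DMF, 60 °C
Reagents that add atoms: none
Why: Anti-Markovnikov hydroboration of the terminal alkene followed by B-alkyl Suzuki–Miyaura coupling at the aryl C–Br bond; the primary C–Cl bond is inert to this palladium catalyst and to aqueous phosphate at 60 °C.

Step 2
Reactants: 4 1-(5-chloropentyl)-3,5-dimethoxybenzene; 5 11-bromo-1-undecene
Product: 7 1-(hexadec-15-en-1-yl)-3,5-dimethoxybenzene, via 5-(3,5-dimethoxyphenyl)pentylmagnesium chloride 6 (not isolated)
Conditions: Mg, BrCH2CH2Br (cat.), THF, reflux; then 5, Li2CuCl4 (3 mol %), THF, −10 °C to rt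
Reagents that add atoms: none
Why: Copper-catalysed sp3–sp3 coupling (Kochi type) of a primary alkyl Grignard reagent with a primary alkyl bromide should join the C5 and C11 pieces; aryl ethers and the terminal alkene do not react under these conditions.

Step 3
Reactants: 7 1-(hexadec-15-en-1-yl)-3,5-dimethoxybenzene
Product: 8 2-bromo-1-(hexadec-15-en-1-yl)-3,5-dimethoxybenzene
Conditions: NBS (1.0 equiv), MeCN, 0 °C, dark
Reagents that add atoms: N-bromosuccinimide, O=C1CCC(=O)N1Br
Why: Electrophilic aromatic bromination should go to the carbon ortho to the chain and para to a methoxy group, which is less crowded than the carbon between the two methoxy groups and has an equivalent twin; under polar, non-radical conditions the doubly activated ring should react far faster than the isolated alkene.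

Step 4
Reactants: 8 2-bromo-1-(hexadec-15-en-1-yl)-3,5-dimethoxybenzene
Product: 11 2-(hexadec-15-en-1-yl)-4,6-dimethoxyphenol, via aryllithium 9 (not isolated), via dimethyl arylboronate 10 (not isolated)
Conditions: n-BuLi, THF, −78 °C; B(OMe)3, −78 °C to rt; then 30% H2O2, aq. NaOH, 0 °C to rt
Reagents that add atoms: hydrogen peroxide, OO
Why: Bromine–lithium exchange, borylation and oxidative aryl migration from boron to oxygen should put the hydroxyl exactly where the bromine was; the alkene is inert to n-BuLi at −78 °C and to alkaline peroxide.

Step 5
Reactants: 11 2-(hexadec-15-en-1-yl)-4,6-dimethoxyphenol; 12 methyl 3-bromo-5-methoxybenzoate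
Product: 15 3-[16-(2-hydroxy-3,5-dimethoxyphenyl)hexadecyl]-5-methoxybenzoic acid, via O,C-bis(9-BBN) adduct 13 (not isolated), via coupled methyl ester 14 (not isolated)
Conditions: 9-BBN (2.5 equiv), THF, 0 °C to rt; then 12, Pd(dppf)Cl2 (5 mol %), aq. K3PO4, THF/DMF, 60 °C; then LiOH·H2O, MeOH/H2O, 60 °C; aq. HCl work-up
Reagents that add atoms: lithium hydroxide, [Li+].[OH-]
Why: One equivalent of borane is spent on the phenolic O–H and a second hydroborates the alkene; B-alkyl Suzuki–Miyaura coupling at the unhindered ring A bromide and saponification in the same flask should give the hydroxy acid, which acid–base extraction separates from neutral boron residues.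

Step 6
Reactants: 15 3-[16-(2-hydroxy-3,5-dimethoxyphenyl)hexadecyl]-5-methoxybenzoic acid
Product: 17 macrolactone (23-membered ring A benzoate of the ring B phenol), via mixed 2,4,6-trichlorobenzoic anhydride 16 (not isolated)
Conditions: 2,4,6-trichlorobenzoyl chloride, Et3N, THF, rt; then slow addition to DMAP, toluene, 90 °C (final 1 mM)
Reagents that add atoms: none
Why: Yamaguchi macrolactonisation: DMAP attacks the unhindered ring A carbonyl of the mixed anhydride, and the acylpyridinium ion should acylate the phenol intramolecularly; slow addition keeps the stationary concentration low enough to favour the 23-membered ring over oligoesters.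

Step 7
Reactants: 17 macrolactone (23-membered ring A benzoate of the ring B phenol)
Product: 18 tri-O-methylgrevirobstol B
Conditions: Ni(cod)2 (20 mol %), 3,4-bis(dicyclohexylphosphino)thiophene (40 mol %), K3PO4 (1.5 equiv), m-xylene, reflux (bath 150 °C), argon sweep
Reagents that add atoms: none
Why: Proposed new method: zerovalent nickel carrying the chelating, electron-rich bisphosphine should insert into the acyl C–O bond of the aryl benzoate, the acyl nickel aryloxide should lose CO by migration of the ring A carbon to nickel, and C–O reductive elimination from the resulting aryl nickel aryloxide should join ring A C5 to the ring B oxygen and regenerate zerovalent nickel. The closest known reaction type is the nickel- or palladium-catalysed decarbonylative etherification of aryl esters of azine carboxylic acids with this ligand, and the decarbonylative biaryl couplings of plain phenyl benzoates show that insertion and CO loss also occur on benzoates; new here are C–O reductive elimination from a nickel-bound benzene ring without a ring nitrogen and the macrocyclic setting. The 22-membered ring is closed by contraction of the 23-membered lactone within a nickelacycle, so the closure is unimolecular, needs no dilution and has no oligomerisation channel. No stereocentre is formed. The step needs insertion at the acyl C–O bond and not at ring B C1–O or at an aryl C–OMe bond: ring B C1 is shielded by the C2 methoxy group and the C6 chain, and the methyl ethers have no reaction partner that would make their cleavage productive. It also needs reductive elimination to outrun protonation of the aryl nickel species and carbonyl-retaining migration of the ester around ring A: the electron-rich, doubly ortho-substituted aryloxide should eliminate readily through steric relief, its C2 methoxy oxygen can keep it on nickel, anhydrous K3PO4 removes proton sources, and the argon sweep takes CO out of the refluxing solvent before it binds zerovalent nickel.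

Step 8
Reactants: 18 tri-O-methylgrevirobstol B
Product: 19 grevirobstol B
Conditions: BBr3 (6 equiv), CH2Cl2, −78 °C to rt; then H2O, 0 °C
Reagents that add atoms: none
Why: Lewis-acid cleavage of aryl methyl ethers (bromide attacks the methyl group of the boron-complexed ether) should free all three phenols, while the diaryl ether offers no sp3 carbon and stays intact; quench and extraction under argon with dilute acid protect the electron-rich ring B.

## Compound list

1 | 5-chloropent-1-ene | C=CCCCCl | starting material
2 | 1-bromo-3,5-dimethoxybenzene | COc1cc(Br)cc(OC)c1 | starting material
3 | B-(5-chloropentyl)-9-borabicyclo[3.3.1]nonane (not isolated) | ClCCCCCB1C2CCCC1CCC2 | intermediate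
4 | 1-(5-chloropentyl)-3,5-dimethoxybenzene | COc1cc(CCCCCCl)cc(OC)c1 | intermediate
5 | 11-bromo-1-undecene | C=CCCCCCCCCCBr | starting material
6 | 5-(3,5-dimethoxyphenyl)pentylmagnesium chloride (not isolated) | COc1cc(CCCCC[Mg]Cl)cc(OC)c1 | intermediate
7 | 1-(hexadec-15-en-1-yl)-3,5-dimethoxybenzene | COc1cc(CCCCCCCCCCCCCCC=C)cc(OC)c1 | intermediate
8 | 2-bromo-1-(hexadec-15-en-1-yl)-3,5-dimethoxybenzene | COc1cc(OC)c(Br)c(CCCCCCCCCCCCCCC=C)c1 | intermediate
9 | [2-(hexadec-15-en-1-yl)-4,6-dimethoxyphenyl]lithium (not isolated) | COc1cc(OC)c([Li])c(CCCCCCCCCCCCCCC=C)c1 | intermediate
10 | dimethyl [2-(hexadec-15-en-1-yl)-4,6-dimethoxyphenyl]boronate (not isolated) | COB(OC)c1c(OC)cc(OC)cc1CCCCCCCCCCCCCCC=C | intermediate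
11 | 2-(hexadec-15-en-1-yl)-4,6-dimethoxyphenol | COc1cc(OC)c(O)c(CCCCCCCCCCCCCCC=C)c1 | intermediate
12 | methyl 3-bromo-5-methoxybenzoate | COC(=O)c1cc(Br)cc(OC)c1 | starting material
13 | O,C-bis(9-BBN) adduct of 11: B-aryloxy-9-BBN ester carrying a 16-(9-borabicyclo[3.3.1]nonan-9-yl)hexadecyl chain (not isolated) | COc1cc(OC)c(OB2C3CCCC2CCC3)c(CCCCCCCCCCCCCCCCB2C3CCCC2CCC3)c1 | intermediate
14 | methyl 3-[16-(2-hydroxy-3,5-dimethoxyphenyl)hexadecyl]-5-methoxybenzoate (not isolated) | COC(=O)c1cc(OC)cc(CCCCCCCCCCCCCCCCc2cc(OC)cc(OC)c2O)c1 | intermediate
15 | 3-[16-(2-hydroxy-3,5-dimethoxyphenyl)hexadecyl]-5-methoxybenzoic acid | OC(=O)c1cc(OC)cc(CCCCCCCCCCCCCCCCc2cc(OC)cc(OC)c2O)c1 | intermediate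
16 | mixed anhydride of 15 with 2,4,6-trichlorobenzoic acid (not isolated) | O=C(OC(=O)c1c(Cl)cc(Cl)cc1Cl)c1cc(OC)cc(CCCCCCCCCCCCCCCCc2cc(OC)cc(OC)c2O)c1 | intermediate
17 | 23-membered macrolactone, ring A benzoate of the ring B phenol (OMe at ring A C1, ring B C2 and C4) | COc1cc2cc(c1)C(=O)Oc1c(OC)cc(OC)cc1CCCCCCCCCCCCCCCC2 | intermediate
18 | tri-O-methylgrevirobstol B (22-membered diaryl ether) | COc1cc2cc(c1)Oc1c(OC)cc(OC)cc1CCCCCCCCCCCCCCCC2 | intermediate
19 | grevirobstol B | Oc1cc2cc(c1)Oc1c(O)cc(O)cc1CCCCCCCCCCCCCCCC2 | target

## Step count and risk

Total step count: 8. Longest linear sequence: 8 steps (1 and 2 to 19); 5 and 12 enter as catalogue compounds.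

**Step 7 (key step, new method).** Most likely failure: C–O reductive elimination does not compete. The acyl nickel aryloxide may then simply revert, move the ester around ring A with the carbonyl retained, or be protonated after CO loss so that the ring opens. Retained CO may also tie up zerovalent nickel. The cause is the absence of the ring nitrogen that makes the known substrates electron-poor at the reacting carbon.

Fallback with known chemistry, from 11 back to 18: an Ullmann-type coupling of 11 with 1-bromo-3-iodo-5-methoxybenzene in excess (CuI, picolinic acid, K3PO4, DMSO, 85 °C) should react at the C–I bond only and give 1-bromo-3-[2-(hexadec-15-en-1-yl)-4,6-dimethoxyphenoxy]-5-methoxybenzene F1. No ring is closed in this hindered etherification. Hydroboration with 9-BBN then gives the B-alkyl-9-BBN adduct F2, and an intramolecular B-alkyl Suzuki–Miyaura coupling at high dilution (Pd(dppf)Cl2, AsPh3, Cs2CO3, DMF/THF/H2O, slow addition) closes the 22-membered ring through the ring A C3–CH2 bond and delivers 18.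

**Step 6.** Most likely failure: slow acylation of the doubly ortho-substituted phenol, so that intermolecular ester formation or transfer of the trichlorobenzoyl group takes over.

Fallback, from 11 back to 17: the ester bond is made first and intermolecularly. Steglich esterification of 11 with 3-bromo-5-methoxybenzoic acid (EDC·HCl, DMAP, CH2Cl2) gives 2-(hexadec-15-en-1-yl)-4,6-dimethoxyphenyl 3-bromo-5-methoxybenzoate F3. Hydroboration gives its B-alkyl-9-BBN adduct F4, and a macrocyclising B-alkyl Suzuki–Miyaura coupling (Pd(dppf)Cl2, AsPh3, K3PO4, DMF/THF with little water, 50 °C, slow addition) gives 17. This also bypasses step 5.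

**Step 5.** Most likely failure: incomplete hydroboration because the phenol consumes borane, or loss of material through air oxidation of the electron-rich phenoxide and catalyst inhibition under the basic coupling conditions.

Fallback, from 7 back to 15: the coupling is done before ring B is oxygenated. Hydroboration of 7 gives the B-alkyl-9-BBN adduct F5, and coupling with 12 (Pd(dppf)Cl2, aq. K3PO4) gives methyl 3-[16-(3,5-dimethoxyphenyl)hexadecyl]-5-methoxybenzoate F6. Bromination with NBS should take place only on the far more electron-rich ring B and give methyl 3-[16-(2-bromo-3,5-dimethoxyphenyl)hexadecyl]-5-methoxybenzoate F7. Palladium-catalysed hydroxylation with Pd2(dba)3, 2-di-tert-butylphosphino-2',4',6'-triisopropylbiphenyl and KOH in dioxane/H2O at 100 °C replaces bromine by hydroxyl and hydrolyses the ester in the same flask, giving 15 after acidification.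

**Step 3.** Most likely failure: addition of electrophilic bromine to the terminal alkene, or a second bromination of the activated ring.

Fallback, from 4 back to 8: the ring is brominated before the alkene is present. NBS on 4 gives 2-bromo-1-(5-chloropentyl)-3,5-dimethoxybenzene F8. A Finkelstein exchange (NaI, acetone, reflux) gives 2-bromo-1-(5-iodopentyl)-3,5-dimethoxybenzene F9. The roles in the chain coupling are then reversed: undec-10-enylmagnesium bromide F10, made from 5 and Mg, is coupled with F9 under Li2CuCl4 catalysis at −10 °C, where the hindered aryl bromide should stay untouched, giving 8.

## Further compounds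

F1 | step 7 | 1-bromo-3-[2-(hexadec-15-en-1-yl)-4,6-dimethoxyphenoxy]-5-methoxybenzene | COc1cc(Br)cc(Oc2c(OC)cc(OC)cc2CCCCCCCCCCCCCCC=C)c1
F2 | step 7 | B-alkyl-9-BBN adduct of F1 | COc1cc(Br)cc(Oc2c(OC)cc(OC)cc2CCCCCCCCCCCCCCCCB2C3CCCC2CCC3)c1
F3 | step 6 | 2-(hexadec-15-en-1-yl)-4,6-dimethoxyphenyl 3-bromo-5-methoxybenzoate | COc1cc(Br)cc(c1)C(=O)Oc1c(OC)cc(OC)cc1CCCCCCCCCCCCCCC=C
F4 | step 6 | B-alkyl-9-BBN adduct of F3 | COc1cc(Br)cc(c1)C(=O)Oc1c(OC)cc(OC)cc1CCCCCCCCCCCCCCCCB1C2CCCC1CCC2
F5 | step 5 | B-[16-(3,5-dimethoxyphenyl)hexadecyl]-9-borabicyclo[3.3.1]nonane | COc1cc(CCCCCCCCCCCCCCCCB2C3CCCC2CCC3)cc(OC)c1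
F6 | step 5 | methyl 3-[16-(3,5-dimethoxyphenyl)hexadecyl]-5-methoxybenzoate | COC(=O)c1cc(OC)cc(CCCCCCCCCCCCCCCCc2cc(OC)cc(OC)c2)c1
F7 | step 5 | methyl 3-[16-(2-bromo-3,5-dimethoxyphenyl)hexadecyl]-5-methoxybenzoate | COC(=O)c1cc(OC)cc(CCCCCCCCCCCCCCCCc2cc(OC)cc(OC)c2Br)c1
F8 | step 3 | 2-bromo-1-(5-chloropentyl)-3,5-dimethoxybenzene | COc1cc(OC)c(Br)c(CCCCCCl)c1
F9 | step 3 | 2-bromo-1-(5-iodopentyl)-3,5-dimethoxybenzene | COc1cc(OC)c(Br)c(CCCCCI)c1
F10 | step 3 | undec-10-enylmagnesium bromide | C=CCCCCCCCCC[Mg]Br
A1 | alternative 1 | macrocyclic methyl 1-aryloxy-4-hydroxy-2-oxocyclohexa-3,5-diene-1-carboxylate (racemic at the blocked carbon) | COc1cc2cc(c1)OC1(C(=O)OC)C(=O)C=C(O)C=C1CCCCCCCCCCCCCCCC2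
A2 | alternative 1 | dimethyl 2-[3-methoxy-5-(19-oxoicos-17-yn-1-yl)phenoxy]malonate | COc1cc(OC(C(=O)OC)C(=O)OC)cc(CCCCCCCCCCCCCCCCC#CC(C)=O)c1
A3 | alternative 2 | macrocyclic bis(pinacol boronate) at ring A C1 and ring B C4 | COc1cc(B3OC(C)(C)C(C)(C)O3)cc2c1Oc1cc(B3OC(C)(C)C(C)(C)O3)cc(c1)CCCCCCCCCCCCCCCC2
A4 | alternative 2 | 22-membered diaryl ether macrocycle with only the ring B C2 methoxy group | COc1cccc2c1Oc1cccc(c1)CCCCCCCCCCCCCCCC2
A5 | alternative 3 | grevirobstol B ring B dimethyl ether | Oc1cc2cc(c1)Oc1c(OC)cc(OC)cc1CCCCCCCCCCCCCCCC2
A6 | alternative 3 | 3-[16-(2-ethynyloxy-3,5-dimethoxyphenyl)hexadecyl]cyclobut-2-en-1-one | C#COc1c(OC)cc(OC)cc1CCCCCCCCCCCCCCCCC1=CC(=O)C1
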